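The route rests on cutting the C3–C3a bond of the dihydrobenzofuran. C3 is a benzylic carbinol carbon (it carries the acetoxy group) joined to the aromatic carbon C3a, which lies ortho to the ring oxygen O1. This is the retron of an aryl–metal addition to an aldehyde. The precursor is an open-chain (S)-α-aryloxy-β,γ-unsaturated aldehyde whose aryl ring bears iodine ortho to the ether oxygen. An intramolecular Nozaki–Hiyama–Kishi reaction closes the furan ring and sets C3 trans to the C2 isopropenyl group by 1,2-induction. C2 comes from a palladium-catalysed asymmetric etherification, the side-chain carbinol from asymmetric transfer hydrogenation, and the enal from late allylic oxidation of the isopropenyl methyl group.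

Key step: step 4

Remark: benzofuran numbering (O1, C2, C3, C3a, C4–C7, C7a) is used throughout. The (R,R)-ligand named in step 2 is the enantiomer expected to give the (S)-ether; its mirror image is used if the first run shows the opposite sense.

Step 1
Reactants: 1 methacrolein
Product: 2 racemic 2-(prop-1-en-2-yl)oxirane
Conditions: Me3S+ I−, n-BuLi, THF, −10 °C; then 1, −10 °C → rt; pentane extraction, fractional distillation
Reagents that add atoms: trimethylsulfonium iodide, C[S+](C)C.[I-]
Why: Corey–Chaykovsky epoxidation, in which the unstabilised sulfonium ylide adds 1,2 to the enal carbonyl and the betaine closes to the oxirane with loss of Me2S; the racemate is what the dynamic kinetic step 2 needs.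

Step 2
Reactants: 2 racemic 2-(prop-1-en-2-yl)oxirane; 3 1-(4-hydroxy-3-iodophenyl)ethan-1-one
Product: 4 (2S)-2-(4-acetyl-2-iodophenoxy)-3-methylbut-3-en-1-ol
Conditions: Pd2(dba)3·CHCl3 (1 mol %), (R,R)-DACH-phenyl Trost ligand (3 mol %), CH2Cl2, rt
Reagents that add atoms: none
Why: Tsuji–Trost allylic etherification run as a dynamic kinetic asymmetric transformation: zerovalent palladium opens both enantiomers of 2 to one π-allyl complex whose faces interconvert through the unsubstituted CH2 terminus, the alkoxide deprotonates phenol 3 and guides it to the adjacent branched carbon, the ligand pocket sets C2 as (S), and ionisation of the vinyl epoxide should be much faster at room temperature than oxidative addition to the C–I bond.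

Step 3
Reactants: 4 (2S)-2-(4-acetyl-2-iodophenoxy)-3-methylbut-3-en-1-ol
Product: 5 (2S)-2-(4-acetyl-2-iodophenoxy)-3-methylbut-3-enal
Conditions: Dess–Martin periodinane, NaHCO3, CH2Cl2, 0 °C; crude aldehyde used at once
Reagents that add atoms: none
Why: Dess–Martin oxidation stops at the aldehyde, and the buffered, non-basic medium should spare the α-aryloxy allylic C2–H from epimerisation and from migration of the double bond into conjugation.

Step 4
Reactants: 5 (2S)-2-(4-acetyl-2-iodophenoxy)-3-methylbut-3-enal
Product: 6 1-[(2S,3R)-3-hydroxy-2-(prop-1-en-2-yl)-2,3-dihydro-1-benzofuran-5-yl]ethan-1-one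
Conditions: CrCl2 (4 equiv), NiCl2 (1 mol %), degassed DMF, rt; aqueous work-up
Reagents that add atoms: none
Why: Zerovalent nickel, formed from NiCl2 by CrCl2, inserts into the C–I bond, the aryl group is passed to chromium, and the σ-aryl species of trivalent chromium adds to the aldehyde held four atoms away; the closest known reaction type is the intramolecular Nozaki–Hiyama–Kishi addition of aryl and alkenyl iodides to aldehydes. The dihydrofuran ring closes in the 5-exo-trig mode at the carbonyl carbon, which creates the C3–C3a bond. The new stereocentre C3 is set by 1,2-induction from C2: in the forming five-membered ring the bulky chromium-bound oxygen should sit anti to the isopropenyl group, so that only the small C3–H eclipses it, which gives the 2,3-trans (3R) alcohol. The step needs chemoselectivity for the aldehyde over the aryl methyl ketone and over the isopropenyl C=C, which also lies 5-exo to the aryl–metal bond; the first follows from the known aldehyde preference of organochromium reagents, the second from the fact that σ-arylchromium species do not carbometallate unactivated alkenes, helped by a low, phosphine-free nickel loading that keeps the aryl–nickel intermediate short-lived. The non-basic medium should leave the enolisable C2 centre of 5 untouched, and any cis isomer is removed by chromatography at this stage.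

Step 5
Reactants: 6 1-[(2S,3R)-3-hydroxy-2-(prop-1-en-2-yl)-2,3-dihydro-1-benzofuran-5-yl]ethan-1-one
Product: 7 (2S,3R)-5-acetyl-2-(prop-1-en-2-yl)-2,3-dihydro-1-benzofuran-3-yl acetate
Conditions: Ac2O, pyridine, DMAP (cat.), CH2Cl2, 0 °C → rt
Reagents that add atoms: acetic anhydride, CC(=O)OC(C)=O
Why: DMAP-catalysed O-acylation of the secondary benzylic alcohol takes place at oxygen, so C3 keeps its configuration.

Step 6
Reactants: 7 (2S,3R)-5-acetyl-2-(prop-1-en-2-yl)-2,3-dihydro-1-benzofuran-3-yl acetate
Product: 8 (2S,3R)-5-[(1R)-1-hydroxyethyl]-2-(prop-1-en-2-yl)-2,3-dihydro-1-benzofuran-3-yl acetate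
Conditions: RuCl(p-cymene)[(R,R)-TsDPEN] (1 mol %), HCO2H/Et3N (5:2 azeotrope), CH2Cl2, rt
Reagents that add atoms: none
Why: Noyori-type asymmetric transfer hydrogenation of the aryl methyl ketone, in which the (R,R)-catalyst should deliver hydride to give the (R)-carbinol under catalyst control (the ring stereocentres are remote) and leaves the isolated alkene and the acetate alone.

Step 7
Reactants: 8 (2S,3R)-5-[(1R)-1-hydroxyethyl]-2-(prop-1-en-2-yl)-2,3-dihydro-1-benzofuran-3-yl acetate
Product: 9 (1R)-1-[(2S,3R)-3-acetoxy-2-(prop-1-en-2-yl)-2,3-dihydro-1-benzofuran-5-yl]ethyl (2E)-2-methylbut-2-enoate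
Conditions: tigloyl chloride, pyridine, DMAP (cat.), CH2Cl2, 0 °C → rt
Reagents that add atoms: (2E)-2-methylbut-2-enoyl chloride (tigloyl chloride), C/C=C(\C)C(=O)Cl
Why: Acylation at oxygen retains the (R)-carbinol configuration, the pyridine base prevents acid-promoted ionisation of the p-alkoxybenzylic alcohol, and the tiglate is the thermodynamically preferred E isomer so its geometry should hold.

Step 8
Reactants: 9 (1R)-1-[(2S,3R)-3-acetoxy-2-(prop-1-en-2-yl)-2,3-dihydro-1-benzofuran-5-yl]ethyl (2E)-2-methylbut-2-enoate
Product: 11 (1R)-1-[(2S,3R)-3-acetoxy-2-(3-oxoprop-1-en-2-yl)-2,3-dihydro-1-benzofuran-5-yl]ethyl (2E)-2-methylbut-2-enoate (CNP0294391.1), via allylic alcohol 10 (not isolated)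
Conditions: SeO2 (0.5 equiv), t-BuOOH, CH2Cl2, rt; then activated MnO2 added to the same flask, rt
Reagents that add atoms: tert-butyl hydroperoxide, CC(C)(C)OO (terminal oxygen source); selenium dioxide, O=[Se]=O (passes the oxygen on)
Why: Selenium dioxide allylic oxidation (ene reaction, then [2,3]-sigmatropic shift) should attack the methyl group of the 1,1-disubstituted alkene in preference to the C2 methine, which is deactivated by the aryloxy group, while the electron-poor tiglate stays inert, and MnO2 then oxidises only the primary allylic alcohol to the enal without touching a stereocentre.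

Compound list
1 | methacrolein (2-methylprop-2-enal) | C=C(C)C=O | starting material
2 | racemic 2-(prop-1-en-2-yl)oxirane | C=C(C)C1CO1 | intermediate
3 | 1-(4-hydroxy-3-iodophenyl)ethan-1-one | CC(=O)c1ccc(O)c(I)c1 | starting material
4 | (2S)-2-(4-acetyl-2-iodophenoxy)-3-methylbut-3-en-1-ol | C=C(C)[C@@H](CO)Oc1ccc(C(C)=O)cc1I | intermediate
5 | (2S)-2-(4-acetyl-2-iodophenoxy)-3-methylbut-3-enal | C=C(C)[C@@H](C=O)Oc1ccc(C(C)=O)cc1I | intermediate
6 | 1-[(2S,3R)-3-hydroxy-2-(prop-1-en-2-yl)-2,3-dihydro-1-benzofuran-5-yl]ethan-1-one (2,3-trans) | C=C(C)[C@@H]1Oc2ccc(C(C)=O)cc2[C@H]1O | intermediate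
7 | (2S,3R)-5-acetyl-2-(prop-1-en-2-yl)-2,3-dihydro-1-benzofuran-3-yl acetate | C=C(C)[C@@H]1Oc2ccc(C(C)=O)cc2[C@H]1OC(C)=O | intermediate
8 | (2S,3R)-5-[(1R)-1-hydroxyethyl]-2-(prop-1-en-2-yl)-2,3-dihydro-1-benzofuran-3-yl acetate | C=C(C)[C@@H]1Oc2ccc([C@@H](C)O)cc2[C@H]1OC(C)=O | intermediate
9 | (1R)-1-[(2S,3R)-3-acetoxy-2-(prop-1-en-2-yl)-2,3-dihydro-1-benzofuran-5-yl]ethyl (2E)-2-methylbut-2-enoate | C=C(C)[C@@H]1Oc2ccc([C@@H](C)OC(=O)/C(C)=C/C)cc2[C@H]1OC(C)=O | intermediate
10 | (1R)-1-[(2S,3R)-3-acetoxy-2-(3-hydroxyprop-1-en-2-yl)-2,3-dihydro-1-benzofuran-5-yl]ethyl (2E)-2-methylbut-2-enoate (not isolated) | C=C(CO)[C@@H]1Oc2ccc([C@@H](C)OC(=O)/C(C)=C/C)cc2[C@H]1OC(C)=O | intermediate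
11 | (1R)-1-[(2S,3R)-3-acetoxy-2-(3-oxoprop-1-en-2-yl)-2,3-dihydro-1-benzofuran-5-yl]ethyl (2E)-2-methylbut-2-enoate (CNP0294391.1) | C=C(C=O)[C@@H]1Oc2ccc([C@@H](C)OC(=O)/C(C)=C/C)cc2[C@H]1OC(C)=O | target

Total step count: 8. Longest linear sequence: 8 steps (1 to 11); phenol 3 enters at step 2.

Steps most likely to fail

Step 4 (key step). The addition may show poor facial selectivity at the aldehyde, with the oxygen ending up cis to the isopropenyl group; part of the aryl–nickel species may also be lost to insertion into the isopropenyl double bond. The fallback sets out from 5 and comes back at 7. The cyclisation is still run on 5, and the 2,3-cis alcohol 1-[(2S,3S)-3-hydroxy-2-(prop-1-en-2-yl)-2,3-dihydro-1-benzofuran-5-yl]ethan-1-one F1 is carried on instead of being discarded. Mitsunobu esterification with acetic acid (PPh3, DIAD, toluene, 0 °C) should displace the activated C3 oxygen with inversion, acetate entering anti to the isopropenyl group, and give acetate 7 directly. The 5-acetyl group, para to O1, disfavours ionisation at C3 and should keep the substitution on the SN2 path.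

Step 2. Enantio- or regiocontrol in the attack on the 2-methyl-substituted π-allyl complex may be insufficient, or the product ether may re-ionise (the acidic phenol is a fair leaving group), which would erode the ee and leak material to the linear ether. The fallback sets out from 3 and comes back at 4; it makes the stereocentre outside the coupling. Isopropenylmagnesium bromide is added to (tert-butyldimethylsilyloxy)acetaldehyde (THF, −78 °C) to give racemic 1-[(tert-butyldimethylsilyl)oxy]-3-methylbut-3-en-2-ol F2. Sharpless kinetic resolution (Ti(OiPr)4, D-(−)-diisopropyl tartrate, t-BuOOH, 4 Å molecular sieves, CH2Cl2, −20 °C) should leave (2R)-1-[(tert-butyldimethylsilyl)oxy]-3-methylbut-3-en-2-ol F3 and consume the (S)-enantiomer as (1R)-2-[(tert-butyldimethylsilyl)oxy]-1-[(2R)-2-methyloxiran-2-yl]ethan-1-ol F4, which is separated. Mitsunobu etherification of phenol 3 with F3 (PPh3, DIAD, toluene, 0 °C) should go with inversion to 1-(4-{[(2S)-1-[(tert-butyldimethylsilyl)oxy]-3-methylbut-3-en-2-yl]oxy}-3-iodophenyl)ethan-1-one F5. Removal of the silyl group (TBAF, AcOH, THF, 0 °C) gives 4.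

Step 8. Hydrogen abstraction may occur at the wrong allylic site (C2–H instead of the methyl group), or selenium acids may promote ionisation of the two benzylic esters. The fallback sets out from 9 and comes back at 11. Ene-type chlorination with hypochlorous acid made in situ (Ca(OCl)2, solid CO2, CH2Cl2/H2O, 0 °C) should give (1R)-1-[(2S,3R)-3-acetoxy-2-(3-chloroprop-1-en-2-yl)-2,3-dihydro-1-benzofuran-5-yl]ethyl (2E)-2-methylbut-2-enoate F6. Ganem-type oxidation with N-methylmorpholine N-oxide (NaI cat., MeCN, rt) then converts the CH2Cl group into the aldehyde of 11; both allyl termini are CH2, so direct and allylic displacement lead to the same product.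

Further compounds
F1 | step 4 | 1-[(2S,3S)-3-hydroxy-2-(prop-1-en-2-yl)-2,3-dihydro-1-benzofuran-5-yl]ethan-1-one | C=C(C)[C@@H]1Oc2ccc(C(C)=O)cc2[C@@H]1O
F2 | step 2 | racemic 1-[(tert-butyldimethylsilyl)oxy]-3-methylbut-3-en-2-ol | C=C(C)C(O)CO[Si](C)(C)C(C)(C)C
F3 | step 2 | (2R)-1-[(tert-butyldimethylsilyl)oxy]-3-methylbut-3-en-2-ol | C=C(C)[C@@H](O)CO[Si](C)(C)C(C)(C)C
F4 | step 2 | (1R)-2-[(tert-butyldimethylsilyl)oxy]-1-[(2R)-2-methyloxiran-2-yl]ethan-1-ol | C[C@@]1(CO1)[C@H](O)CO[Si](C)(C)C(C)(C)C
F5 | step 2 | 1-(4-{[(2S)-1-[(tert-butyldimethylsilyl)oxy]-3-methylbut-3-en-2-yl]oxy}-3-iodophenyl)ethan-1-one | C=C(C)[C@@H](CO[Si](C)(C)C(C)(C)C)Oc1ccc(C(C)=O)cc1I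
F6 | step 8 | (1R)-1-[(2S,3R)-3-acetoxy-2-(3-chloroprop-1-en-2-yl)-2,3-dihydro-1-benzofuran-5-yl]ethyl (2E)-2-methylbut-2-enoate | C=C(CCl)[C@@H]1Oc2ccc([C@@H](C)OC(=O)/C(C)=C/C)cc2[C@H]1OC(C)=O
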